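Readings and results were computed for an exercise; noise was put on by code.

- delta: solid electrophile 0.50 M; nucleophile 3 equiv; free base 1.1 equiv; protic impurity 10 mM; the very flask that is asked about, followed so far
- flask: solid electrophile 0.50 M; nucleophile 3.00 equiv; free base 1.10 equiv; protic impurity 10.0 mM; time 5.0 h

delta run (percent of the solid electrophile charged)

| time / min | solid electrophile / % | target / % |
|---|---|---|
| 20.0 | 78.5 | 4.1 |
| 40.0 | 66.1 | 10.6 |
| 60.0 | 54.9 | 19.1 |
| 80.0 | 46.3 | 27.0 |
| 90.0 | 40.8 | 30.7 |
| 120 | 28.3 | 43.1 |

(scatter of a reading: 0.5 percentage points)

- given per volume of solution although it is solid: solid electrophile
- candidate steps: electrophile + nucleophile -> acid set free + target; nucleophile + acid set free <-> protonated nucleophile; acid set free + free base <-> salt of the base; protic impurity + free base -> quenched reagent; solid electrophile <-> electrophile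
- at the start none of the solid electrophile is in solution
- what has only dissolved of solid electrophile counts as not reacted
- the earlier runs do not show how much of nucleophile is bound; that part of a forecast is a guess

* part of the solid electrophile that has reacted (what has only dissolved counts as not reacted) at 5.0 h
* share of the unused nucleophile that is free and not bound as protonated nucleophile, at 5.0 h

- In the delta run, from 90.0 min to 120 min, the solid electrophile lost 12 percentage points and the target gained 12 points, about the same, so in this flask dissolved electrophile held near 28.5 % of the charge.
- We freeze that level and write the rate as s · c(electrophile), with s a pseudo-first-order constant. The readings give s = 0.0145 /min while about 87.7 % of the nucleophile remained unconsumed.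
- Dividing gives 0.0165 /min, the start constant, s at the full nucleophile charge; s falls in step with the share of nucleophile left free.
- At its reading pace the solid lasts until about 3.13 h, which leaves 1.87 h of pure decay.
- Over that tail, consumption slows the start constant by a factor of about 71.4 %. Binding is unread, and any bound nucleophile slows it further.
- Our reckoning therefore gives about 92.4 % reacted, an estimate from scattered readings.
- The forecast says 84 % (77 % to 90 %), lower than ours, and 85 % free (65 % to 99 %), adding “The share is a guess”.

    electrophile + nucleophile → acid set free + target (k = 0.0115 /M/min)
    nucleophile + acid set free ⇌ protonated nucleophile, settled at all times (K = 70.0 /M)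
    acid set free + free base ⇌ salt of the base, settled at all times (K = 880 /M)
    protic impurity + free base → quenched reagent (k = 4.90 /M/min)
    solid electrophile ⇌ electrophile, rate k5*(cs5 - [electrophile]) while solid is left; crystals form when [electrophile] > cs5 (solubility = 0.200 M, k = 0.0349 /min)

- The flask gives 91.3 % reacted and 88.5 % free at 5.0 h, with 61.6 % of the charged nucleophile still free. The start constant has then fallen to 0.0102 /min. Consumption accounts for a factor of 0.696 and binding for the remaining 0.885.
- In the neighbour flask with 1.80 equiv of nucleophile, the start constant scales to 0.00990 /min. Averaged with the 55 % left at the end, and with the dissolved level frozen, it gives about 65.6 % of target over 5.0 h; the computed flask gives 70.2 %.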